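**Retrosynthetic overview**

1. The target is opened at the two bonds of a C3‑radical cascade (7‑exo, then 5‑exo), which leads back to bicyclic triketone 20. Forward, this cascade closes the seven‑membered ring of the homoadamantane and then the cyclopentane.
2. 20 comes from bicyclic vinylogous ester 18 by bridgehead C5 geranylation and O‑demethylation.
3. 18 comes from monocyclic diazo ketone 16, a 4‑methoxycyclopent‑4‑ene‑1,3‑dione. One operation closes the cyclohexanone ring (C1–C9 bond) and widens the five‑membered enedione ring (C2, C3, C4, C5, C9) to the six‑membered ring C1–C5/C9.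
4. Enabling feature: C1 is the only carbon of the tricarbonyl ring that bears an exocyclic C=O (isobutyryl), and it lies between ring carbonyls C2 and C9 and next to quaternary C8. It can therefore enter as an α‑diazo ketone carbon, already bonded to C8, that inserts into the C9–C2 bond.
5. 16 comes from ring 14 (6‑methylhept‑5‑en‑2‑one plus diethyl oxalate) and aldehyde 9 (3,3‑dimethylglutaric anhydride, Evans prenylation sets C7, the only stereocentre that is carried in).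

Key step: step 10

Remark: locants follow the usual numbering of these bicycles (C1 = isobutyryl bridgehead, C2–C4 = dicarbonyl bridge, C5 = geranyl bridgehead, C6–C8 = CH2–CH–CMe2, C9 = bridging C=O). 13 and 20 are drawn as one enol tautomer, and 16 is assumed to be a mixture of C5 epimers that interconvert through the enol.

**Route**

Step 1
Reactants: 1 3,3‑dimethylglutaric anhydride
Product: 2 3,3,6‑trimethyl‑5‑oxoheptanoic acid
Conditions: i‑PrMgCl (1.05 equiv), THF, −78 → −20 °C; 1 M HCl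
Reagents that add atoms: isopropylmagnesium chloride, CC(C)[Mg]Cl
Why: Mono‑addition of a Grignard reagent to a cyclic anhydride should stop at the keto acid, because ring opening leaves an unreactive magnesium carboxylate and the adduct collapses only on work‑up (no stereocentre).

Step 2
Reactants: 2 3,3,6‑trimethyl‑5‑oxoheptanoic acid
Product: 4 (S)‑4‑benzyl‑3‑(3,3,6‑trimethyl‑5‑oxoheptanoyl)oxazolidin‑2‑one, via mixed pivalic anhydride 3 (not isolated)
Conditions: PivCl, Et3N, THF, −20 °C; then (S)‑4‑benzyloxazolidin‑2‑one, LiCl, −20 °C → rt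
Reagents that add atoms: (S)‑4‑benzyloxazolidin‑2‑one, O=C1OC[C@H](Cc2ccccc2)N1; pivaloyl chloride, CC(C)(C)C(=O)Cl (its atoms stay in 3 only)
Why: Mixed‑anhydride N‑acylation of an Evans auxiliary (LiCl/Et3N protocol) should occur at the less hindered acyl carbon of 3 and creates no stereocentre.

Step 3
Reactants: 4 (S)‑4‑benzyl‑3‑(3,3,6‑trimethyl‑5‑oxoheptanoyl)oxazolidin‑2‑one
Product: 5 (S)‑4‑benzyl‑3‑[(2S)‑3,3,6‑trimethyl‑2‑(3‑methylbut‑2‑en‑1‑yl)‑5‑oxoheptanoyl]oxazolidin‑2‑one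
Conditions: NaHMDS (1.1 equiv), THF, −78 °C; prenyl bromide, −78 → −40 °C
Reagents that add atoms: prenyl bromide, CC(C)=CCBr
Why: Evans alkylation, in which the imide (more acidic than the ketone) gives the chelated Z‑enolate and prenyl bromide enters opposite to the benzyl group, should set the future C7 as (2S).

Step 4
Reactants: 5 (S)‑4‑benzyl‑3‑[(2S)‑3,3,6‑trimethyl‑2‑(3‑methylbut‑2‑en‑1‑yl)‑5‑oxoheptanoyl]oxazolidin‑2‑one
Product: 7 (S)‑4‑benzyl‑3‑[(2S)‑4‑diazo‑3,3,6‑trimethyl‑2‑(3‑methylbut‑2‑en‑1‑yl)‑5‑oxoheptanoyl]oxazolidin‑2‑one, via trifluoroacetyl ketone 6 (not isolated)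
Conditions: LiHMDS (1.1 equiv), THF, −78 °C; CF3CO2CH2CF3; then MsN3, Et3N, H2O, MeCN, rt
Reagents that add atoms: methanesulfonyl azide, CS(=O)(=O)N=[N+]=[N-]; 2,2,2‑trifluoroethyl trifluoroacetate, O=C(OCC(F)(F)F)C(F)(F)F (its atoms stay in 6 only)
Why: Detrifluoroacetylative (Danheiser) diazo transfer should work because kinetic enolisation takes the ketone CH2 (the α‑branched imide resists enolisation by A(1,3) strain), and the sulfonyl azide then exchanges the trifluoroacetyl group for N2 without touching the stereocentre.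

Step 5
Reactants: 7 (S)‑4‑benzyl‑3‑[(2S)‑4‑diazo‑3,3,6‑trimethyl‑2‑(3‑methylbut‑2‑en‑1‑yl)‑5‑oxoheptanoyl]oxazolidin‑2‑one
Product: 8 (6S)‑4‑diazo‑7‑hydroxy‑2,5,5‑trimethyl‑6‑(3‑methylbut‑2‑en‑1‑yl)heptan‑3‑one
Conditions: NaBH4, THF–H2O (4:1), 0 °C → rt
Reagents that add atoms: none
Why: Reductive cleavage of an N‑acyloxazolidinone by borohydride should take place at the exocyclic imide carbonyl, while the diazo ketone carbonyl (amide‑like through the diazo group) is left, with retention at the stereocentre.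

Step 6
Reactants: 8 (6S)‑4‑diazo‑7‑hydroxy‑2,5,5‑trimethyl‑6‑(3‑methylbut‑2‑en‑1‑yl)heptan‑3‑one
Product: 9 (2S)‑4‑diazo‑3,3,6‑trimethyl‑2‑(3‑methylbut‑2‑en‑1‑yl)‑5‑oxoheptanal
Conditions: Dess–Martin periodinane, pyridine, CH2Cl2, 0 °C → rt
Reagents that add atoms: none
Why: Dess–Martin oxidation under pyridine buffering should give the aldehyde without protonating the diazo group, and the hindered α‑centre (next to a quaternary carbon) should not epimerise.

Step 7
Reactants: 10 6‑methylhept‑5‑en‑2‑one; 11 diethyl oxalate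
Product: 13 3‑(3‑methylbut‑2‑en‑1‑yl)cyclopentane‑1,2,4‑trione, via diketo ester 12 (not isolated)
Conditions: NaOEt (2.2 equiv), 11 (1.0 equiv), EtOH, 0 °C → reflux; cold 2 M HCl
Reagents that add atoms: none
Why: The classical oxalate annulation of a methyl ketone (crossed Claisen at CH3, then Dieckmann‑type closure from the α′‑CH2 onto the α‑keto ester) should give the trione, with one equivalent of oxalate to avoid C‑ethoxalylation and a cold acid work‑up that spares the prenyl group.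

Step 8
Reactants: 13 3‑(3‑methylbut‑2‑en‑1‑yl)cyclopentane‑1,2,4‑trione
Product: 14 4‑methoxy‑5‑(3‑methylbut‑2‑en‑1‑yl)cyclopent‑4‑ene‑1,3‑dione
Conditions: TMSCHN2, MeOH–toluene (1:4), 0 °C
Reagents that add atoms: trimethylsilyldiazomethane, C[Si](C)(C)C=[N+]=[N-]
Why: O‑Methylation of the acidic 2‑enol (the tautomer conjugated with C4=O) by a diazoalkane should give the methoxy enedione, as known for the 5‑methyl analogue.

Step 9
Reactants: 9 (2S)‑4‑diazo‑3,3,6‑trimethyl‑2‑(3‑methylbut‑2‑en‑1‑yl)‑5‑oxoheptanal; 14 4‑methoxy‑5‑(3‑methylbut‑2‑en‑1‑yl)cyclopent‑4‑ene‑1,3‑dione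
Product: 16 2‑[(2R)‑4‑diazo‑3,3,6‑trimethyl‑2‑(3‑methylbut‑2‑en‑1‑yl)‑5‑oxoheptyl]‑4‑methoxy‑5‑(3‑methylbut‑2‑en‑1‑yl)cyclopent‑4‑ene‑1,3‑dione (both C2 epimers of the ring), via Knoevenagel alkylidene 15 (not isolated)
Conditions: Hantzsch ester (1.1 equiv), L‑proline (20 mol %), CH2Cl2, rt
Reagents that add atoms: none
Why: Organocatalytic reductive alkylation of a cyclic 1,3‑dione (Knoevenagel condensation, then conjugate hydride transfer from the Hantzsch ester) should give the mono‑alkylated dione, whose new ring stereocentre lies between two carbonyls and stays epimerisable, while the hindered chain stereocentre is not touched.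

Step 10
Reactants: 16 2‑[(2R)‑4‑diazo‑3,3,6‑trimethyl‑2‑(3‑methylbut‑2‑en‑1‑yl)‑5‑oxoheptyl]‑4‑methoxy‑5‑(3‑methylbut‑2‑en‑1‑yl)cyclopent‑4‑ene‑1,3‑dione
Product: 18 (1S,5R,7R)‑1‑isobutyryl‑2‑methoxy‑8,8‑dimethyl‑3,7‑bis(3‑methylbut‑2‑en‑1‑yl)bicyclo[3.3.1]non‑2‑ene‑4,9‑dione, via diazonium alkoxide 17 (not isolated)
Conditions: Sc(OTf)3 (20 mol %), 2,6‑lutidine (10 mol %), 4 Å MS, CH2Cl2, −20 °C → rt
Reagents that add atoms: none
Why: Proposed new method: Sc(III) activates the C9 carbonyl (the only ketone of 16 that is not a vinylogous ester, and chelated through the neighbouring OMe), the diazo carbon adds to it, and in betaine 17 the electron‑rich alkenyl carbon C2 migrates from C9 to C1 anti to the leaving N2 (Tiffeneau–Demjanov/semipinacol), so that C1 is formally inserted into the C9–C2 bond; the closest known reactions are Sc(OTf)3‑ or BF3‑promoted homologations of cyclic ketones with α‑alkyl‑α‑diazo carbonyl compounds and their intramolecular versions, which have not been run on a cyclopent‑4‑ene‑1,3‑dione with a tert‑alkyl diazo ketone. Ring closures: the cyclohexanone ring (C1, C5–C9) closes by 6‑exo‑trig attack of C1 on C9=O, and the 1,2‑shift then widens the enedione ring from five atoms (C2–C5, C9) to six (C1–C5, C9), which turns the cis‑fused bicycle 17 into the bridged bicyclo[3.3.1]nonane. Stereocontrol: C7 is the only fixed stereocentre; in the chair transition state its prenyl group is equatorial, N2 is axial and the C9–C2 bond is antiperiplanar to it, an arrangement open to only one C5 epimer, which is resupplied because C5–H (between C4=O and C9=O) epimerises under the conditions, so both epimers of 16 should funnel into the (1S,5R,7R) product with the C7 prenyl endo (syn to C3). Selectivity needed: attack at C9 and not C4 (secured by the vinylogous‑ester deactivation of C4), alkenyl migration and not C5‑alkyl migration or epoxide closure (secured by the antiperiplanar C2 and the high migratory aptitude of an α‑alkoxyalkenyl group), and no carbene reactions at the trisubstituted alkenes (secured by a Lewis acid in place of a carbene‑forming metal).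

Step 11
Reactants: 18 (1S,5R,7R)‑1‑isobutyryl‑2‑methoxy‑8,8‑dimethyl‑3,7‑bis(3‑methylbut‑2‑en‑1‑yl)bicyclo[3.3.1]non‑2‑ene‑4,9‑dione
Product: 19 (1S,5R,7R)‑5‑[(2E)‑3,7‑dimethylocta‑2,6‑dien‑1‑yl]‑1‑isobutyryl‑2‑methoxy‑8,8‑dimethyl‑3,7‑bis(3‑methylbut‑2‑en‑1‑yl)bicyclo[3.3.1]non‑2‑ene‑4,9‑dione
Conditions: LDA (1.5 equiv), THF, −78 °C; geranyl bromide, −78 → −30 °C
Reagents that add atoms: geranyl bromide, CC(C)=CCC/C(C)=C/CBr
Why: Bridgehead (α′) lithiation of the vinylogous ester at C5–H (flanked by C4=O and C9=O, C3 being blocked) followed by alkylation with an allylic bromide is established on such bicyclo[3.3.1]nonane triones and can only occur with retention at the bridgehead.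

Step 12
Reactants: 19 (1S,5R,7R)‑5‑[(2E)‑3,7‑dimethylocta‑2,6‑dien‑1‑yl]‑1‑isobutyryl‑2‑methoxy‑8,8‑dimethyl‑3,7‑bis(3‑methylbut‑2‑en‑1‑yl)bicyclo[3.3.1]non‑2‑ene‑4,9‑dione
Product: 20 (1S,5R,7R)‑5‑[(2E)‑3,7‑dimethylocta‑2,6‑dien‑1‑yl]‑2‑hydroxy‑1‑isobutyryl‑8,8‑dimethyl‑3,7‑bis(3‑methylbut‑2‑en‑1‑yl)bicyclo[3.3.1]non‑2‑ene‑4,9‑dione
Conditions: LiCl (5 equiv), DMSO, 120 °C; dilute HCl
Reagents that add atoms: none
Why: SN2 demethylation of the vinylogous methyl ester by chloride in hot DMSO (Krapcho‑type) should free the enolised 2,4‑diketone without affecting the stereocentres.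

Step 13
Reactants: 20 (1S,5R,7R)‑5‑[(2E)‑3,7‑dimethylocta‑2,6‑dien‑1‑yl]‑2‑hydroxy‑1‑isobutyryl‑8,8‑dimethyl‑3,7‑bis(3‑methylbut‑2‑en‑1‑yl)bicyclo[3.3.1]non‑2‑ene‑4,9‑dione
Product: 21 target CNP0379246.1
Conditions: Mn(OAc)3·2H2O (2.2 equiv), degassed EtOH, rt → 50 °C (no Cu(II))
Reagents that add atoms: none
Why: Mn(III) oxidation of the enolised 1,3‑diketone should give the C3 radical, which can be reached by the endo C7‑prenyl alkene only on its lower face (7‑exo‑trig, closing the homoadamantane; the CMe2 end must turn to the C1/C2 side, the orientation the target requires), after which chair‑like 5‑exo‑trig closure onto the C3‑prenyl alkene should place the new isopropyl‑bearing carbon trans to the cage CH2 (Beckwith–Houk), and the last tertiary radical should take a hydrogen atom from ethanol because no Cu(II) is present.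

**Compound list**

1 | 3,3‑dimethylglutaric anhydride | CC1(C)CC(=O)OC(=O)C1 | starting material
2 | 3,3,6‑trimethyl‑5‑oxoheptanoic acid | CC(C)C(=O)CC(C)(C)CC(=O)O | intermediate
3 | 3,3,6‑trimethyl‑5‑oxoheptanoic pivalic anhydride | CC(C)C(=O)CC(C)(C)CC(=O)OC(=O)C(C)(C)C | intermediate
4 | (S)‑4‑benzyl‑3‑(3,3,6‑trimethyl‑5‑oxoheptanoyl)oxazolidin‑2‑one | CC(C)C(=O)CC(C)(C)CC(=O)N1[C@@H](Cc2ccccc2)COC1=O | intermediate
5 | (S)‑4‑benzyl‑3‑[(2S)‑3,3,6‑trimethyl‑2‑(3‑methylbut‑2‑en‑1‑yl)‑5‑oxoheptanoyl]oxazolidin‑2‑one | CC(C)C(=O)CC(C)(C)[C@H](CC=C(C)C)C(=O)N1[C@@H](Cc2ccccc2)COC1=O | intermediate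
6 | (S)‑4‑benzyl‑3‑[(2S)‑3,3,6‑trimethyl‑2‑(3‑methylbut‑2‑en‑1‑yl)‑5‑oxo‑4‑(trifluoroacetyl)heptanoyl]oxazolidin‑2‑one (C4 epimers) | CC(C)C(=O)C(C(=O)C(F)(F)F)C(C)(C)[C@H](CC=C(C)C)C(=O)N1[C@@H](Cc2ccccc2)COC1=O | intermediate
7 | (S)‑4‑benzyl‑3‑[(2S)‑4‑diazo‑3,3,6‑trimethyl‑2‑(3‑methylbut‑2‑en‑1‑yl)‑5‑oxoheptanoyl]oxazolidin‑2‑one | CC(C)C(=O)C(=[N+]=[N-])C(C)(C)[C@H](CC=C(C)C)C(=O)N1[C@@H](Cc2ccccc2)COC1=O | intermediate
8 | (6S)‑4‑diazo‑7‑hydroxy‑2,5,5‑trimethyl‑6‑(3‑methylbut‑2‑en‑1‑yl)heptan‑3‑one | CC(C)C(=O)C(=[N+]=[N-])C(C)(C)[C@H](CC=C(C)C)CO | intermediate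
9 | (2S)‑4‑diazo‑3,3,6‑trimethyl‑2‑(3‑methylbut‑2‑en‑1‑yl)‑5‑oxoheptanal | CC(C)C(=O)C(=[N+]=[N-])C(C)(C)[C@H](CC=C(C)C)C=O | intermediate
10 | 6‑methylhept‑5‑en‑2‑one | CC(=O)CCC=C(C)C | starting material
11 | diethyl oxalate | CCOC(=O)C(=O)OCC | starting material
12 | ethyl 8‑methyl‑2,4‑dioxonon‑7‑enoate | CCOC(=O)C(=O)CC(=O)CCC=C(C)C | intermediate
13 | 3‑(3‑methylbut‑2‑en‑1‑yl)cyclopentane‑1,2,4‑trione (2‑enol drawn) | OC1=C(CC=C(C)C)C(=O)CC1=O | intermediate
14 | 4‑methoxy‑5‑(3‑methylbut‑2‑en‑1‑yl)cyclopent‑4‑ene‑1,3‑dione | COC1=C(CC=C(C)C)C(=O)CC1=O | intermediate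
15 | 2‑[(2R)‑4‑diazo‑3,3,6‑trimethyl‑2‑(3‑methylbut‑2‑en‑1‑yl)‑5‑oxoheptylidene]‑4‑methoxy‑5‑(3‑methylbut‑2‑en‑1‑yl)cyclopent‑4‑ene‑1,3‑dione (E/Z) | COC1=C(CC=C(C)C)C(=O)C(=C[C@@H](CC=C(C)C)C(C)(C)C(=[N+]=[N-])C(=O)C(C)C)C1=O | intermediate
16 | 2‑[(2R)‑4‑diazo‑3,3,6‑trimethyl‑2‑(3‑methylbut‑2‑en‑1‑yl)‑5‑oxoheptyl]‑4‑methoxy‑5‑(3‑methylbut‑2‑en‑1‑yl)cyclopent‑4‑ene‑1,3‑dione (C2 epimers) | COC1=C(CC=C(C)C)C(=O)C(C[C@@H](CC=C(C)C)C(C)(C)C(=[N+]=[N-])C(=O)C(C)C)C1=O | intermediate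
17 | zwitterionic C1‑diazonium C9‑alkoxide, cis‑fused five/six‑membered bicycle (C1–C9 bond formed, C7 prenyl equatorial) | [O-][C@]12C(OC)=C(CC=C(C)C)C(=O)[C@H]1C[C@@H](CC=C(C)C)C(C)(C)[C@@]2([N+]#N)C(=O)C(C)C | intermediate
18 | (1S,5R,7R)‑1‑isobutyryl‑2‑methoxy‑8,8‑dimethyl‑3,7‑bis(3‑methylbut‑2‑en‑1‑yl)bicyclo[3.3.1]non‑2‑ene‑4,9‑dione (C7 prenyl endo) | [C@@H]12C[C@@H](CC=C(C)C)C(C)(C)[C@](C(=O)C(C)C)(C2=O)C(OC)=C(CC=C(C)C)C1=O | intermediate
19 | (1S,5R,7R)‑5‑[(2E)‑3,7‑dimethylocta‑2,6‑dien‑1‑yl]‑1‑isobutyryl‑2‑methoxy‑8,8‑dimethyl‑3,7‑bis(3‑methylbut‑2‑en‑1‑yl)bicyclo[3.3.1]non‑2‑ene‑4,9‑dione | CC(C)=CCC/C(C)=C/C[C@@]12C[C@@H](CC=C(C)C)C(C)(C)[C@](C(=O)C(C)C)(C2=O)C(OC)=C(CC=C(C)C)C1=O | intermediate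
20 | (1S,5R,7R)‑5‑[(2E)‑3,7‑dimethylocta‑2,6‑dien‑1‑yl]‑2‑hydroxy‑1‑isobutyryl‑8,8‑dimethyl‑3,7‑bis(3‑methylbut‑2‑en‑1‑yl)bicyclo[3.3.1]non‑2‑ene‑4,9‑dione | CC(C)=CCC/C(C)=C/C[C@@]12C[C@@H](CC=C(C)C)C(C)(C)[C@](C(=O)C(C)C)(C2=O)C(O)=C(CC=C(C)C)C1=O | intermediate
21 | CNP0379246.1: homoadamantane trione with fused 2,2‑dimethyl‑3‑isopropylcyclopentane, C1 isobutyryl, C5 geranyl, C8 gem‑dimethyl | CC(C)=CCC/C(C)=C/C[C@@]12C[C@H]3C[C@@H]4C(C)(C)[C@@H](C(C)C)C[C@]4(C1=O)C(=O)[C@@](C(=O)C(C)C)(C2=O)C3(C)C | target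

**Count and risks**

Total step count: 13. Longest linear sequence: 11 steps (1–6, then 9–13).

Steps most likely to fail:

1. Step 10 (Proposed new method). The hindered tert‑alkyl diazo carbon may add to C9 too slowly, so that protonation of the diazo group, attack at C4, collapse of the betaine to an epoxide or migration of C5 takes over. The fallback builds the same two bonds one after the other with known reactions and a C5‑quaternary substrate. It sets out from 5. LiBH4 in wet THF should reduce imide and ketone to (2S)‑3,3,6‑trimethyl‑2‑(3‑methylbut‑2‑en‑1‑yl)heptane‑1,5‑diol F1. Dess–Martin oxidation should give (2S)‑3,3,6‑trimethyl‑2‑(3‑methylbut‑2‑en‑1‑yl)‑5‑oxoheptanal F2. Reductive Knoevenagel alkylation of 14 as in step 9 should give the diazo‑free analogue of 16, F3. C‑Geranylation with geranyl bromide and K2CO3 in acetone (O‑alkylation would create a cyclopentadienone) should give the C2‑quaternary dione as both epimers, F4. Intramolecular aldol addition of the kinetic lithium enolate (LDA, THF, −78 °C) to C9 is open only to the epimer that can hold the C7 prenyl equatorial, and should give the cis‑fused ketol F5. Hypervalent‑iodine oxidation (PhI(OAc)2, KOH, MeOH) should then induce the 1,2‑shift of C2 from C9 to the iodanyl‑bearing C1, the oxidative ring expansion known for fused hydroxy ketones in this family. The fallback returns to the route at 19, at the cost of the epimer funnel.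

2. Step 13. The last tertiary radical may be oxidised (to an isopropenyl group or an acetate) before it finds a hydrogen atom, and the orientation of the alkene in the first ring closure may not be the one required. The fallback makes the radical reductively. It sets out from 20. NBS in CH2Cl2 at −78 °C should brominate the enol carbon to give the 3‑bromo‑2,4,9‑trione F6. Bu3SnH with AIBN in benzene at 80 °C should then generate the same C3 radical, and the cascade ends by hydrogen transfer from the stannane, which returns to the route at 21.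

3. Step 11. Bridgehead deprotonation may be incomplete, or the lithiated bridgehead may not be alkylated by the bulky allylic bromide. The fallback installs the geranyl group before the ring expansion. It sets out from 16. Geranyl bromide and K2CO3 in acetone should give the C2‑geranylated diazo dione as both epimers, F7. The conditions of step 10 should convert the epimer that can place the C7 prenyl equatorial, returning to the route at 19. Without the epimerisable C–H only that epimer is used.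

**Further compounds**

F1 | step 10 | (2S)‑3,3,6‑trimethyl‑2‑(3‑methylbut‑2‑en‑1‑yl)heptane‑1,5‑diol (C5 epimers) | CC(C)C(O)CC(C)(C)[C@H](CC=C(C)C)CO
F2 | step 10 | (2S)‑3,3,6‑trimethyl‑2‑(3‑methylbut‑2‑en‑1‑yl)‑5‑oxoheptanal | CC(C)C(=O)CC(C)(C)[C@H](CC=C(C)C)C=O
F3 | step 10 | 4‑methoxy‑5‑(3‑methylbut‑2‑en‑1‑yl)‑2‑[(2R)‑3,3,6‑trimethyl‑2‑(3‑methylbut‑2‑en‑1‑yl)‑5‑oxoheptyl]cyclopent‑4‑ene‑1,3‑dione (C2 epimers) | COC1=C(CC=C(C)C)C(=O)C(C[C@@H](CC=C(C)C)C(C)(C)CC(=O)C(C)C)C1=O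
F4 | step 10 | 2‑[(2E)‑3,7‑dimethylocta‑2,6‑dien‑1‑yl]‑4‑methoxy‑5‑(3‑methylbut‑2‑en‑1‑yl)‑2‑[(2R)‑3,3,6‑trimethyl‑2‑(3‑methylbut‑2‑en‑1‑yl)‑5‑oxoheptyl]cyclopent‑4‑ene‑1,3‑dione (C2 epimers) | CC(C)=CCC/C(C)=C/CC1(C[C@@H](CC=C(C)C)C(C)(C)CC(=O)C(C)C)C(=O)C(CC=C(C)C)=C(OC)C1=O
F5 | step 10 | cis‑fused aldol ketol (C9 carbinol bonded to C1–H, C5 geranyl, C7 prenyl equatorial; C1 epimers) | O[C@]12C(OC)=C(CC=C(C)C)C(=O)[C@@]1(C/C=C(\C)CCC=C(C)C)C[C@@H](CC=C(C)C)C(C)(C)C2C(=O)C(C)C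
F6 | step 13 | (1S,5S,7R)‑3‑bromo‑5‑[(2E)‑3,7‑dimethylocta‑2,6‑dien‑1‑yl]‑1‑isobutyryl‑8,8‑dimethyl‑3,7‑bis(3‑methylbut‑2‑en‑1‑yl)bicyclo[3.3.1]nonane‑2,4,9‑trione (C3 epimers) | CC(C)=CCC/C(C)=C/C[C@@]12C[C@@H](CC=C(C)C)C(C)(C)[C@](C(=O)C(C)C)(C2=O)C(=O)C(Br)(CC=C(C)C)C1=O
F7 | step 11 | 2‑[(2R)‑4‑diazo‑3,3,6‑trimethyl‑2‑(3‑methylbut‑2‑en‑1‑yl)‑5‑oxoheptyl]‑2‑[(2E)‑3,7‑dimethylocta‑2,6‑dien‑1‑yl]‑4‑methoxy‑5‑(3‑methylbut‑2‑en‑1‑yl)cyclopent‑4‑ene‑1,3‑dione (C2 epimers) | CC(C)=CCC/C(C)=C/CC1(C[C@@H](CC=C(C)C)C(C)(C)C(=[N+]=[N-])C(=O)C(C)C)C(=O)C(CC=C(C)C)=C(OC)C1=O
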